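**Strategy.** The route disconnects the seven-membered ring at C3–C4 and the cyclobutane at C1–C2 (tricyclo[5.4.0.0^{2,8}]undecane numbering). One flask makes both bonds from a monocyclic epoxy keto ester. The methyl ketone enolate (C4) acylates the ester (C3), using the 1,3-dioxygen pattern C3/C5 of the seven-membered ring. The γ-carbon (C2) of the resulting 1,3-diketone dianion then opens the cyclohexane epoxide at C1, whose oxygen stays on C11, the future enone carbonyl 1,4 to C3 across the cyclobutane. The precursor, a cis-disubstituted cyclohexene oxide, comes from an enantioselective Diels–Alder reaction; reagent-controlled diketone reduction, allylic oxidation and acylation complete the target.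

Key step: step 8

Remark (labels): C1 = bridgehead CH next to the ketone C11; C2 = methyl-bearing quaternary carbon; C3, C5 = ester-bearing carbons; C4 = the CH2 between them; C6 = CMe2; C7, C8 = the other cyclobutane CH groups; C9, C10 = alkene carbons.
Remark (assumption): the catalyst enantiomer in step 4 is chosen to deliver 9 as drawn, and the sense of induction in step 10 is taken from the accepted transition-state models of the oxazaborolidine catalysts.

Step 1
Reactants: 1 2-methylpropanenitrile; 2 (E)-but-2-enal
Product: 3 (E)-3-hydroxy-2,2-dimethylhex-4-enenitrile (racemic)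
Conditions: LiN(i-Pr)2, THF, −78 °C; then 2, −78 °C; H2O
Reagents that add atoms: none
Why: Nitrile aldol-type 1,2-addition: the lithiated nitrile adds to the aldehyde carbonyl at −78 °C and creates the quaternary carbon C6, the carbinol centre being removed in step 2.

Step 2
Reactants: 3 (E)-3-hydroxy-2,2-dimethylhex-4-enenitrile
Product: 5 (E)-2,2-dimethylhexa-3,5-dienenitrile, via allylic mesylate 4 (not isolated)
Conditions: MsCl, Et3N, CH2Cl2, 0 °C; then DBU, 40 °C
Reagents that add atoms: none
Why: Mesylation and DBU-promoted 1,4-elimination (vinylogous E2) should give the conjugated (E)-diene, since the quaternary neighbour rules out SN2 and E1cB pathways and the (E)-geometry is the more stable.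

Step 3
Reactants: 5 (E)-2,2-dimethylhexa-3,5-dienenitrile
Product: 7 (E)-3,3-dimethylhepta-4,6-dien-2-one, via N-lithio ketimine 6 (not isolated)
Conditions: MeLi, Et2O, 0 → 25 °C; then 1 M HCl, 0 °C
Reagents that add atoms: methyllithium [Li]C; water O
Why: Addition of an organolithium to a non-enolizable nitrile stops at the N-lithio ketimine, which aqueous acid hydrolyses to the methyl ketone (C5 and C4).

Step 4
Reactants: 7 (E)-3,3-dimethylhepta-4,6-dien-2-one; 8 (E)-pent-3-en-2-one
Product: 9 3-[(1R,5R,6S)-6-acetyl-5-methylcyclohex-2-en-1-yl]-3-methylbutan-2-one (acetyl cis to the ketone side chain, methyl trans to acetyl)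
Conditions: 8 (3 equiv), 3,3-diphenyl-1-(o-tolyl)tetrahydro-1H,3H-pyrrolo[1,2-c][1,3,2]oxazaborole (20 mol %, used as whichever enantiomer furnishes (1R,5R,6S)-9), HNTf2 (18 mol %), CH2Cl2, −20 °C
Reagents that add atoms: none
Why: Catalytic enantioselective Diels–Alder reaction with a chiral oxazaborolidinium Lewis acid: the 1-alkyl diene adds "ortho" to the activated enone, the endo transition state sets acetyl cis to the side chain at C7, the (E)-enone fixes methyl trans to acetyl, and the catalyst-bound enone exposes one face so that C7 and C8 should form in the absolute configuration shown.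

Step 5
Reactants: 9 3-[(1R,5R,6S)-6-acetyl-5-methylcyclohex-2-en-1-yl]-3-methylbutan-2-one
Product: 10 2-[(1S,2R,6R)-6-methyl-2-(3-methyl-2-oxobutan-3-yl)cyclohex-3-en-1-yl]propanenitrile (both epimers at the nitrile α-carbon C2)
Conditions: TosMIC, KOt-Bu, DME, EtOH (2 equiv), −10 → 25 °C
Reagents that add atoms: TosMIC (p-toluenesulfonylmethyl isocyanide) Cc1ccc(cc1)S(=O)(=O)C[N+]#[C-]
Why: Van Leusen reductive cyanation converts the less hindered ring-bound acetyl group into the α-methyl nitrile (C2, C3) while the neopentyl-type ketone is left; C2 forms as both epimers, which converge in step 8, and C8 is no longer epimerizable afterwards.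

Step 6
Reactants: 10 the nitrile of step 5
Product: 12 methyl 2-[(1S,2R,6R)-6-methyl-2-(3-methyl-2-oxobutan-3-yl)cyclohex-3-en-1-yl]propanoate (both C2 epimers), via methyl imidate 11 (not isolated)
Conditions: HCl (g), MeOH, 0 → 25 °C; then H2O, 25 °C
Reagents that add atoms: methanol CO; water O
Why: Pinner reaction: HCl and methanol give the imidate salt, which water hydrolyses to the methyl ester that serves as acyl donor in step 8.

Step 7
Reactants: 12 the methyl ester of step 6
Product: 13 methyl 2-[(1R,2R,3S,4R,6S)-4-methyl-2-(3-methyl-2-oxobutan-3-yl)-7-oxabicyclo[4.1.0]heptan-3-yl]propanoate (epoxide oxygen trans to both side chains; both C2 epimers)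
Conditions: mCPBA, CH2Cl2, 0 °C
Reagents that add atoms: mCPBA OOC(=O)c1cccc(Cl)c1
Why: Prilezhaev epoxidation of the only alkene from the face opposite the bulky allylic side chain at C7 should place the oxygen trans to both side chains, which sets C1 and C11.

Step 8
Reactants: 13 the epoxy keto ester of step 7
Product: 15 (1R,2R,7S,8S,9R,11S)-11-hydroxy-2,6,6,9-tetramethyltricyclo[5.4.0.0^{2,8}]undecane-3,5-dione, via bicyclic epoxy diketone 14 (not isolated)
Conditions: LiN(SiMe3)2 (2.2 equiv), THF (0.02 M), −78 → 0 °C; then LiN(i-Pr)2 (2 equiv), −78 → 25 °C; then 1 M HCl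
Reagents that add atoms: none
Why: Proposed new method: LiN(SiMe3)2 enolizes only the methyl ketone, whose enolate (C4) acylates the methyl ester (C3) in an intramolecular Claisen (Dieckmann-type) condensation and is parked as the lithium 1,3-diketonate 14; LiN(i-Pr)2 then removes the γ-hydrogen at C2, and the γ-carbon of this dianion opens the epoxide at C1 by SN2, leaving the alkoxide on C11. The closest known reactions are the γ-alkylation of 1,3-dicarbonyl dianions by epoxides and the Stork epoxynitrile cyclization to cyclobutanes; their transannular combination on a 1,3-diketone dianion has not been described. The seven-membered ring closes 7-(enolendo)-exo-trig and the cyclobutane 4-exo-tet. The quaternary centre C2 is set by the seven-membered ring already in place, which holds C3 away from the six-membered ring so that only the methyl group can point over it, and C1 is set by inversion at the epoxide carbon, the epoxide having been placed trans to the side chains in step 7. The step needs acylation before any epoxide opening, C- rather than O-alkylation and attack at C1 rather than C11: lithium ketone enolates open epoxides slowly below 0 °C while the Claisen closure becomes irreversible once the diketonate forms, the dianion reacts at its γ-carbon, the O-alkylated product would be a bridgehead enol ether, and attack at C11 would be a 5-endo-tet opening. Both C2 epimers of 13 converge because that centre is planar in the dianion.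

Step 9
Reactants: 15 the hydroxy diketone of step 8
Product: 17 (1R,2R,7S,8R)-2,6,6,9-tetramethyltricyclo[5.4.0.0^{2,8}]undec-9-ene-3,5,11-trione, via saturated triketone 16 (not isolated)
Conditions: IBX (3.5 equiv), DMSO, 25 → 75 °C
Reagents that add atoms: none
Why: IBX oxidizes the alcohol to the C11 ketone and at 75 °C dehydrogenates it (IBX-mediated dehydrogenation via the enol) toward C10–C9, the only possible direction because C1 is a bridgehead and the diketone is flanked by quaternary carbons.

Step 10
Reactants: 17 the enone diketone of step 9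
Product: 18 (1R,2R,3R,5R,7S,8R)-2,6,6,9-tetramethyltricyclo[5.4.0.0^{2,8}]undec-9-ene-3,5,11-triol (either configuration at C11)
Conditions: (S)-1-methyl-3,3-diphenyltetrahydro-1H,3H-pyrrolo[1,2-c][1,3,2]oxazaborole (0.5 equiv), BH3·SMe2 (4 equiv), THF, −20 °C; then MeOH
Reagents that add atoms: none
Why: CBS reduction: at C3 and C5 the quaternary neighbour is the large and the C4 methylene the small group, so the (S)-catalyst should deliver hydride to give the (R)-carbinol at both centres (anti-diol) under reagent control, the local pseudo-symmetry of the ring leaving little substrate bias, while the enone carbonyl is reduced without consequence.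

Step 11
Reactants: 18 the triol of step 10
Product: 19 (1R,2R,3R,5R,7S,8R)-3,5-dihydroxy-2,6,6,9-tetramethyltricyclo[5.4.0.0^{2,8}]undec-9-en-11-one
Conditions: MnO2 (20 equiv), CH2Cl2, 25 °C
Reagents that add atoms: none
Why: MnO2 oxidizes only the allylic alcohol at C11, which restores the enone and leaves the two hindered saturated carbinols untouched.

Step 12
Reactants: 19 the diol enone of step 11; 20 3-methylbut-2-enoyl chloride
Product: 21 (1R,2R,3R,5R,7S,8R)-2,6,6,9-tetramethyl-11-oxotricyclo[5.4.0.0^{2,8}]undec-9-ene-3,5-diyl bis(3-methylbut-2-enoate) (CNP0105062.1)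
Conditions: 20 (4 equiv), pyridine, 4-(dimethylamino)pyridine (0.2 equiv), CH2Cl2, 0 → 40 °C
Reagents that add atoms: none
Why: Acyl transfer catalysed by 4-(dimethylamino)pyridine esterifies both hindered secondary alcohols with retention, and pyridine as a weak base should avoid deconjugation of the acyl group via the vinylketene.

**Compound list**

1 | 2-methylpropanenitrile | CC(C)C#N | starting material
2 | (E)-but-2-enal | C/C=C/C=O | starting material
3 | (E)-3-hydroxy-2,2-dimethylhex-4-enenitrile (racemic) | C/C=C/C(O)C(C)(C)C#N | intermediate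
4 | (E)-2,2-dimethyl-3-(methylsulfonyloxy)hex-4-enenitrile (racemic, not isolated) | C/C=C/C(OS(C)(=O)=O)C(C)(C)C#N | intermediate
5 | (E)-2,2-dimethylhexa-3,5-dienenitrile | C=C/C=C/C(C)(C)C#N | intermediate
6 | (E)-3,3-dimethylhepta-4,6-dien-2-imine (present as N-lithio salt, not isolated) | CC(=N)C(C)(C)/C=C/C=C | intermediate
7 | (E)-3,3-dimethylhepta-4,6-dien-2-one | CC(=O)C(C)(C)/C=C/C=C | intermediate
8 | (E)-pent-3-en-2-one | C/C=C/C(C)=O | starting material
9 | 3-[(1R,5R,6S)-6-acetyl-5-methylcyclohex-2-en-1-yl]-3-methylbutan-2-one | CC(=O)C(C)(C)[C@@H]1C=CC[C@@H](C)[C@@H]1C(C)=O | intermediate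
10 | 2-[(1S,2R,6R)-6-methyl-2-(3-methyl-2-oxobutan-3-yl)cyclohex-3-en-1-yl]propanenitrile (C2 epimers) | CC(=O)C(C)(C)[C@@H]1C=CC[C@@H](C)[C@@H]1C(C)C#N | intermediate
11 | methyl 2-[(1S,2R,6R)-6-methyl-2-(3-methyl-2-oxobutan-3-yl)cyclohex-3-en-1-yl]propanimidate (as hydrochloride, not isolated) | CC(=O)C(C)(C)[C@@H]1C=CC[C@@H](C)[C@@H]1C(C)C(=N)OC | intermediate
12 | methyl 2-[(1S,2R,6R)-6-methyl-2-(3-methyl-2-oxobutan-3-yl)cyclohex-3-en-1-yl]propanoate (C2 epimers) | CC(=O)C(C)(C)[C@@H]1C=CC[C@@H](C)[C@@H]1C(C)C(=O)OC | intermediate
13 | methyl 2-[(1R,2R,3S,4R,6S)-4-methyl-2-(3-methyl-2-oxobutan-3-yl)-7-oxabicyclo[4.1.0]heptan-3-yl]propanoate (C2 epimers) | CC(=O)C(C)(C)[C@@H]1[C@H]2O[C@H]2C[C@@H](C)[C@@H]1C(C)C(=O)OC | intermediate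
14 | cis-fused bicyclic epoxy 1,3-diketone: cycloheptane-1,3-dione fused to the cyclohexane oxide, epoxide on the face opposite the seven-membered ring (present as lithium enolate, not isolated) | O=C1CC(=O)C(C)[C@H]2[C@H](C)C[C@@H]3O[C@@H]3[C@H]2C1(C)C | intermediate
15 | (1R,2R,7S,8S,9R,11S)-11-hydroxy-2,6,6,9-tetramethyltricyclo[5.4.0.0^{2,8}]undecane-3,5-dione | O=C1CC(=O)[C@@]2(C)[C@@H]3[C@@H](O)C[C@@H](C)[C@H]2[C@@H]3C1(C)C | intermediate
16 | (1R,2R,7S,8S,9R)-2,6,6,9-tetramethyltricyclo[5.4.0.0^{2,8}]undecane-3,5,11-trione (not isolated) | O=C1CC(=O)[C@@]2(C)[C@@H]3C(=O)C[C@@H](C)[C@H]2[C@@H]3C1(C)C | intermediate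
17 | (1R,2R,7S,8R)-2,6,6,9-tetramethyltricyclo[5.4.0.0^{2,8}]undec-9-ene-3,5,11-trione | O=C1CC(=O)[C@@]2(C)[C@@H]3C(=O)C=C(C)[C@H]2[C@@H]3C1(C)C | intermediate
18 | (1R,2R,3R,5R,7S,8R)-2,6,6,9-tetramethyltricyclo[5.4.0.0^{2,8}]undec-9-ene-3,5,11-triol (C11 epimers) | O[C@@H]1C[C@@H](O)[C@@]2(C)[C@@H]3C(O)C=C(C)[C@H]2[C@@H]3C1(C)C | intermediate
19 | (1R,2R,3R,5R,7S,8R)-3,5-dihydroxy-2,6,6,9-tetramethyltricyclo[5.4.0.0^{2,8}]undec-9-en-11-one | O[C@@H]1C[C@@H](O)[C@@]2(C)[C@@H]3C(=O)C=C(C)[C@H]2[C@@H]3C1(C)C | intermediate
20 | 3-methylbut-2-enoyl chloride | CC(C)=CC(Cl)=O | starting material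
21 | (1R,2R,3R,5R,7S,8R)-2,6,6,9-tetramethyl-11-oxotricyclo[5.4.0.0^{2,8}]undec-9-ene-3,5-diyl bis(3-methylbut-2-enoate) | CC(C)=CC(=O)O[C@@H]1C[C@@H](OC(=O)C=C(C)C)[C@@]2(C)[C@@H]3C(=O)C=C(C)[C@H]2[C@@H]3C1(C)C | target

**Totals.** Total step count: 12. Longest linear sequence: 12 steps (1 → 21).

**Steps most likely to fail**

1. Step 8 (Proposed new method). What may go wrong: opening of the epoxide by the first-formed ketone enolate before acylation, O- instead of C-alkylation of the dianion, or base-induced isomerization of the epoxide. Fallback with known reactions, reversing the order of the two bond formations but keeping them in one flask: nitrile 10 is epoxidized (mCPBA) to the epoxy nitrile F1. LiN(i-Pr)2 (1 equiv) and Me3SiCl at −78 °C mask the more acidic methyl ketone as the trimethylsilyl enol ether F2. KN(SiMe3)2 then closes the cyclobutane by Stork epoxynitrile cyclization (4-exo-tet at C1) to the cyclobutane nitrile F3. Bu4NF added to the same flask frees the ketone enolate, which adds to the now non-enolizable nitrile (Thorpe–Ziegler closure of the seven-membered ring) to give the enaminone F4. Aqueous HCl hydrolyses F4 to 15, where the main route resumes. In this variant the configuration at C2 rests on the small linear nitrile taking the position that faces the C6 side chain.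

2. Step 4. What may go wrong: slow cycloaddition of the β-substituted enone with the hindered diene, and poor facial selectivity at the catalyst-bound enone. Fallback by iminium catalysis with the enal in place of the enone: diene 7 and (E)-but-2-enal (2) with (2R,5R)-5-benzyl-2-tert-butyl-3-methylimidazolidin-4-one trifluoroacetate (or its enantiomer, as the face requires) give the aldehyde F5. MeMgBr at −78 °C adds to the aldehyde but not to the hindered ketone and gives the carbinol F6. Dess–Martin oxidation of F6 returns diketone 9.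

3. Step 5. What may go wrong: enolization next to the acetyl group under the basic conditions, which scrambles the cis relationship at C8, and competing cyanation of the second ketone. Fallback that brings in the carbon without base: Petasis methylenation (Cp2TiMe2, 1 equiv) of the less hindered ketone of 9 gives the isopropenyl compound F7. Hydroboration of the 1,1-disubstituted alkene with 9-BBN, then H2O2/NaOH, gives the primary alcohol F8. Jones oxidation (CrO3, H2SO4) gives the acid F9, and Me3SiCHN2 in MeOH returns ester 12.

Further compounds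

F1 | step 8 | epoxy nitrile, the nitrile analogue of 13 | CC(=O)C(C)(C)[C@@H]1[C@H]2O[C@H]2C[C@@H](C)[C@@H]1C(C)C#N
F2 | step 8 | trimethylsilyl enol ether of the methyl ketone of F1 | C=C(O[Si](C)(C)C)C(C)(C)[C@@H]1[C@H]2O[C@H]2C[C@@H](C)[C@@H]1C(C)C#N
F3 | step 8 | 2-hydroxy-4,6-dimethyl-7-[3-methyl-2-(trimethylsilyloxy)but-1-en-3-yl]bicyclo[3.1.1]heptane-6-carbonitrile (nitrile anti to the three-carbon bridge) | C=C(O[Si](C)(C)C)C(C)(C)[C@@H]1[C@H]2[C@@H](O)C[C@@H](C)[C@@H]1[C@@]2(C)C#N
F4 | step 8 | 3-amino-11-hydroxy-2,6,6,9-tetramethyltricyclo[5.4.0.0^{2,8}]undec-3-en-5-one | O=C1C=C(N)[C@@]2(C)[C@@H]3[C@@H](O)C[C@@H](C)[C@H]2[C@@H]3C1(C)C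
F5 | step 4 | aldehyde analogue of 9 (CHO in place of acetyl) | CC(=O)C(C)(C)[C@@H]1C=CC[C@@H](C)[C@@H]1C=O
F6 | step 4 | secondary carbinol from F5 (1-hydroxyethyl in place of acetyl, either carbinol epimer) | CC(=O)C(C)(C)[C@@H]1C=CC[C@@H](C)[C@@H]1C(C)O
F7 | step 5 | isopropenyl analogue of 9 | CC(=O)C(C)(C)[C@@H]1C=CC[C@@H](C)[C@@H]1C(C)=C
F8 | step 5 | primary alcohol from F7 (1-hydroxypropan-2-yl side chain, both epimers) | CC(=O)C(C)(C)[C@@H]1C=CC[C@@H](C)[C@@H]1C(C)CO
F9 | step 5 | carboxylic acid corresponding to ester 12 | CC(=O)C(C)(C)[C@@H]1C=CC[C@@H](C)[C@@H]1C(C)C(=O)O
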